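**Remark on the chemistry:** flavanone numbering (O1, C2, C3, C4, C4a, C5 to C8, C8a) is used for the ring atoms of every intermediate. Ring A is the benzo ring, ring B the oxygen heterocycle and ring C the 2-phenyl group. "Geranyl" stands for (2E)-3,7-dimethylocta-2,6-dien-1-yl. The target is taken as the S enantiomer, which is what the SMILES string encodes.

## Analysis of the target

Target 16 is (S)-6-geranyl-5,7-dihydroxyflavanone, a 2-phenylchroman-4-one. Ring A carries hydroxyls at C5 and C7, the geranyl chain at C6 between them, and a single hydrogen at C8; ring B is the dihydropyranone O1–C2–C3–C4–C4a–C8a. There is one stereocentre, C2 (S), which is benzylic, bonded to O1 and β to the C4 carbonyl, with no second centre to relay from, so it has to be set absolutely. That centre is fragile: under base, ring B opens by β-elimination of the O1 phenoxide across C2–C3 and recloses without facial preference. The geranyl chain has two trisubstituted olefins, the inner one E, which excludes hydrogenolysis, electrophilic halogen and strong acid (the neighbouring phenols would cyclise onto C2'=C3'). On ring A the chain must sit at C6, flanked by both oxygens, while C8 stays a C–H. The strategy rests on the fact that O1 is bonded on one side to the aryl carbon C8a and on the other to the stereocentre C2. Forming O1–C8a rather than the usual O1–C2 allows the C2–O bond to arrive ready-made as a secondary benzylic alcohol, and ring B is then closed without touching C2. With C8a as a chloride, ring A also reduces to a symmetric 5-chlororesorcinol, in which the position between the oxygens is unique and the other two are equivalent.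

## Retrosynthetic reasoning

**16 to 15.** The two phenols are traced back to methoxymethyl ethers in 15. These acetals direct the ring metalations early on, survive strong base and palladium, and come off at the end under dilute acid, conditions under which the flavanone stereocentre is stable.

**15 to 14.** The C4 carbonyl is traced back to the spiro 1,3-dithiane of 14. A free C4 ketone in an open-chain precursor with oxygen on C2 would eliminate across C2–C3 under any base. As a thioketal, C4 cannot acidify C3–H, and the same group is the handle for making the C3–C4 bond.

**14 to 13 (key disconnection).** The O1–C8a bond is cut, giving the chloro alcohol 13. The cut is placed on the aryl side of O1 so that the forward ring closure is a palladium-catalysed aryl C–O coupling. That reaction forms ring B from a preformed (S)-carbinol with retention, because the carbinol C–O bond is not involved. The forward step must make C–O reductive elimination faster than β-hydride elimination of the palladium alkoxide.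

**13 to 10 and 11.** The C3–C4 bond is cut between the dithiane carbon and the CH2 of the hydroxyethyl arm. Forward, the anion of dithiane 10 opens (R)-styrene oxide 11 at its unsubstituted carbon. The stereocentre of 11 is a spectator; it becomes S in 13 only because the CIP priorities change. This is the only point where chirality enters, and it comes from a commercial epoxide.

**10 to 8 and 9.** The dithiane is traced to aldehyde 8 and propane-1,3-dithiol 9. The forward step must convert a hindered, electron-rich aldehyde without disturbing the acetal ethers.

**8 to 6.** The C4a–C4 bond is cut to arene 6. The two remaining ring hydrogens of 6 are equivalent, each lying between chlorine and an acetal ether, so metalation and formylation can give only one aldehyde. That aldehyde has the chloride already ortho to the new carbon, as the key step requires.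

**6 to 2 and 3, and 2 to 1.** The C6–C1' bond is cut to arene 2 and geranyl bromide 3. Arene 2 is metalated at the carbon between its two acetal ethers, which puts the chain at C6 and nowhere else. Arene 2 is the bis-acetal of 5-chlororesorcinol 1.

## Alternatives that were turned down

**Alternative 1: aryne insertion into a chiral β-alkoxy acid.**
- **Disconnection:** C8a–O1 and C4a–C4 together, with ring A inserted between the carboxyl oxygen and the acyl carbon of acid A2.
- **Forward key step:** CsF on silyl triflate A1 generates a strained triple bond across C4a–C8a. The carboxylate of A2 adds at C8a (distal to the C5 oxygen), the aryl anion at C4a attacks the acyl carbon, and acyl transfer gives hydroxy ketone A3. Removal of the benzylic ether and a Mitsunobu closure of O1–C2 with inversion would follow.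
- **For:** two skeletal bonds form in one operation from a chiral-pool acid, and no thioketal is needed. On bond count it is more convergent than the chosen route.
- **Against:** A3 is a β-alkoxy ketone formed in warm, basic fluoride, exactly the conditions for E1cB loss of the C2 oxygen across C2–C3, which destroys the stereocentre. The later Mitsunobu step makes C2 the electrophilic carbon, benzylic and β to a ketone, so elimination and ionisation compete with clean inversion. A1 also needs several steps to place silicon and triflate on a pentasubstituted ring, whereas chloride 6 takes two.
- **Comparison:** the chosen route offers instead that C4 is masked whenever base is present and that C2 is never a reacting centre.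

**Alternative 2: asymmetric carbenoid C–H insertion at C2–C3.**
- **Disconnection:** the C2–C3 bond.
- **Forward key step:** Rh2(PTTL)4 (divalent rhodium, enantiomer chosen for (S)-A5) decomposes diazoketone A4, and the carbenoid at C3 inserts into a benzylic C–H of the O1 benzyl ether, closing ring B and creating C2 to give A5.
- **For:** the flavanone oxidation level appears directly, the stereocentre is made catalytically from an achiral ether, and the silyl ethers of A5 could be removed without acid near the geranyl chain. On step count and on the mildness of the final deprotection it is stronger than the chosen route.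
- **Against:** closing a six-membered ring by insertion competes with attack of O1 on the carbenoid followed by 1,2-benzyl migration, which would contract ring B to five members. A terminal, acceptor-only carbenoid is the least selective class, so the enantioselectivity would depend on the catalyst alone. The two electron-rich olefins of the chain and ring A itself are good carbenoid traps (cyclopropanation, Buchner-type addition). The diazoketone must also be made from a doubly ortho-substituted benzoic acid.
- **Comparison:** the chosen route buys the configuration and only has to preserve it, and none of its reagents attacks the olefins.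

**Alternative 3: carbonylative alkyne annulation to the flavone.**
- **Disconnection:** C4a–C4, C4–C3 and O1–C2.
- **Forward key step:** PdCl2(PPh3)2 (divalent palladium precatalyst) couples iodophenol A6, carbon monoxide A8 and phenylacetylene A7 to an ynone that cyclises 6-endo through the phenol to flavone A9.
- **For:** three bonds form in one flask from simple achiral parts, and this kind of ring construction is well established. On convergence and on the reliability of ring formation it is the strongest of the four.
- **Against:** C2 in A9 is sp2, so the only stereocentre is left unaddressed. An enantioselective 1,4-reduction of C2=C3 would be needed afterwards, and it would have to spare two trisubstituted olefins, stop before C4 is reduced, and act on a 5-oxygenated vinylogous ester that is a poor acceptor. A 5-exo closure also competes in such cyclocarbonylations.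
- **Comparison:** the chosen route is longer, but it fixes the configuration at the first C–C bond formed to the side chain and carries it unchanged to the end.

Key step: step 6

## Route

**Step 1**
Reactants: 1 5-chlororesorcinol (5-chlorobenzene-1,3-diol)
Product: 2 1-chloro-3,5-bis(methoxymethoxy)benzene
Conditions: MOMCl, iPr2NEt, CH2Cl2, 0 °C → rt
Reagents that add atoms: chloromethyl methyl ether (MOMCl), COCCl
Why: O-alkylation of both phenols with the chloromethyl ether (acetal protection); the two acetal ethers serve as ortho-metalation directors and as acid-removable protection for the rest of the route.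

**Step 2**
Reactants: 2 1-chloro-3,5-bis(methoxymethoxy)benzene; 3 geranyl bromide [(2E)-1-bromo-3,7-dimethylocta-2,6-diene]
Product: 6 5-chloro-2-geranyl-1,3-bis(methoxymethoxy)benzene, via aryllithium 4 (not isolated), via arylcopper 5 (not isolated)
Conditions: n-BuLi, THF, −20 °C; CuI, −40 °C; 3, −40 → 0 °C
Reagents that add atoms: none
Why: Directed ortho-metalation at the C–H flanked by both acetal ethers, which chelate the lithium cooperatively; this position is para to chlorine, so the aryllithium cannot lose LiCl. Transmetalation to the arylcopper (monovalent copper) then allows SN2 allylation at C1 of 3 with the E olefin retained.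

**Step 3**
Reactants: 6 5-chloro-2-geranyl-1,3-bis(methoxymethoxy)benzene
Product: 8 6-chloro-3-geranyl-2,4-bis(methoxymethoxy)benzaldehyde, via ring aryllithium 7 (not isolated)
Conditions: n-BuLi, TMEDA, THF, −78 °C; DMF, −78 °C; then H2O
Reagents that add atoms: N,N-dimethylformamide (DMF), CN(C)C=O
Why: Second directed ortho-metalation at one of the two equivalent ring C–H bonds, each activated by an acetal ether and by chlorine, kept at −78 °C so that the ortho-chloro aryllithium does not eliminate LiCl; the aryllithium is then formylated with the formamide (Bouveault formylation). Symmetry allows only one aldehyde, with the chloride ortho to the new carbon.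

**Step 4**
Reactants: 8 6-chloro-3-geranyl-2,4-bis(methoxymethoxy)benzaldehyde; 9 propane-1,3-dithiol
Product: 10 2-[6-chloro-3-geranyl-2,4-bis(methoxymethoxy)phenyl]-1,3-dithiane
Conditions: 9 (1.05 equiv), BF3·OEt2 (0.2 equiv), CH2Cl2, −40 → −20 °C; Et3N quench
Reagents that add atoms: none
Why: Lewis-acid-catalysed dithioacetalisation; the electron-rich aldehyde forms an oxygen-stabilised thionium ion readily. With the dithiol limited to one equivalent, the acid substoichiometric and the temperature low, the aldehyde should be consumed before the acetal ethers are attacked.

**Step 5**
Reactants: 10 2-[6-chloro-3-geranyl-2,4-bis(methoxymethoxy)phenyl]-1,3-dithiane; 11 (R)-styrene oxide [(2R)-2-phenyloxirane]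
Product: 13 (S)-2-{2-[6-chloro-3-geranyl-2,4-bis(methoxymethoxy)phenyl]-1,3-dithian-2-yl}-1-phenylethanol, via 2-lithiodithiane 12 (not isolated)
Conditions: n-BuLi (1.05 equiv), THF, −78 → −30 °C; 11, −30 °C → rt; then H2O
Reagents that add atoms: none
Why: Corey–Seebach umpolung: the sulfur-stabilised C–H, with lithium chelated by the ortho acetal oxygen, is deprotonated, and the anion opens the epoxide by SN2 attack at its unsubstituted CH2. The stereocentre of 11 is not involved; its descriptor changes from R to S only because phenyl now outranks the CH2 group.

**Step 6**
Reactants: 13 (S)-2-{2-[6-chloro-3-geranyl-2,4-bis(methoxymethoxy)phenyl]-1,3-dithian-2-yl}-1-phenylethanol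
Product: 14 (S)-6-geranyl-5,7-bis(methoxymethoxy)-2-phenylspiro[chromane-4,2'-[1,3]dithiane]
Conditions: Pd(OAc)2 (5 mol%), 2-(di-tert-butylphosphino)-1,1'-binaphthyl (7 mol%), Cs2CO3 (1.5 equiv), toluene, 80 °C
Reagents that add atoms: none
Why: Pd(OAc)2 (divalent palladium) is reduced in the flask to zerovalent palladium, which, bound to one bulky electron-rich phosphine, undergoes oxidative addition into the C8a–Cl bond; Cs2CO3 deprotonates the coordinated C2 hydroxyl to give a seven-membered aryl(alkoxo)palladium chelate, and C(sp2)–O reductive elimination releases 14 and the zerovalent catalyst. The closest known reaction type is the palladium-catalysed intramolecular etherification of aryl bromides and chlorides with tethered secondary alcohols to chromans, which is known to proceed on enantioenriched carbinols without erosion. Ring B closes as a six-membered ring at O1–C8a by reductive elimination from that chelate, helped by the quaternary spiro carbon C4 (Thorpe–Ingold compression) and by the ortho relation of tether and chloride. No stereocentre is formed: the carbinol C2–O bond is never broken, so the S configuration brought in with 11 is retained. With C4 held as a thioketal there is no carbonyl to acidify C3–H, so neither enolisation nor elimination across C2–C3 can occur under the carbonate base. The selectivity the step needs is reductive elimination over β-hydride elimination of the benzylic palladium alkoxide, and the di-tert-butyl biaryl ligand secures it by forcing a crowded, low-coordinate intermediate from which C–O bond formation is the faster exit. The chloride is meta to both acetal oxygens and therefore not strongly deactivated toward oxidative addition, and the acetal ethers, thioketal and olefins are inert to the weak base in toluene.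

**Step 7**
Reactants: 14 (S)-6-geranyl-5,7-bis(methoxymethoxy)-2-phenylspiro[chromane-4,2'-[1,3]dithiane]
Product: 15 (S)-6-geranyl-5,7-bis(methoxymethoxy)flavanone
Conditions: MeI, CaCO3, MeCN–H2O (9:1), 45 °C
Reagents that add atoms: water, O
Why: Alkylative dethioacetalisation: S-methylation opens the dithiane to a thionium ion that is strongly stabilised by the ortho and para oxygens of ring A and is captured by water. The conditions are non-oxidising and buffered near neutrality, so the olefins, the acetal ethers and the base-labile C2 centre should be unaffected.

**Step 8**
Reactants: 15 (S)-6-geranyl-5,7-bis(methoxymethoxy)flavanone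
Product: 16 (S)-6-geranyl-5,7-dihydroxyflavanone (target)
Conditions: 3 M aq. HCl, MeOH, 40 °C
Reagents that add atoms: none
Why: Acid-catalysed cleavage of the two aryl methoxymethyl acetals by transacetalisation to the solvent; the ether peri to the carbonyl and the one para to it are both activated. Dilute acid at moderate temperature avoids the base-induced ring opening that racemises flavanones and is mild enough that the trisubstituted olefins should not be protonated.

## Compound list

1 | 5-chlororesorcinol (5-chlorobenzene-1,3-diol) | Oc1cc(O)cc(Cl)c1 | starting material
2 | 1-chloro-3,5-bis(methoxymethoxy)benzene | COCOc1cc(Cl)cc(OCOC)c1 | intermediate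
3 | geranyl bromide [(2E)-1-bromo-3,7-dimethylocta-2,6-diene] | CC(C)=CCC/C(C)=C/CBr | starting material
4 | [4-chloro-2,6-bis(methoxymethoxy)phenyl]lithium | [Li]c1c(OCOC)cc(Cl)cc1OCOC | intermediate
5 | [4-chloro-2,6-bis(methoxymethoxy)phenyl]copper | [Cu]c1c(OCOC)cc(Cl)cc1OCOC | intermediate
6 | 5-chloro-2-geranyl-1,3-bis(methoxymethoxy)benzene | CC(C)=CCC/C(C)=C/Cc1c(OCOC)cc(Cl)cc1OCOC | intermediate
7 | [6-chloro-3-geranyl-2,4-bis(methoxymethoxy)phenyl]lithium | CC(C)=CCC/C(C)=C/Cc1c(OCOC)cc(Cl)c([Li])c1OCOC | intermediate
8 | 6-chloro-3-geranyl-2,4-bis(methoxymethoxy)benzaldehyde | CC(C)=CCC/C(C)=C/Cc1c(OCOC)cc(Cl)c(C=O)c1OCOC | intermediate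
9 | propane-1,3-dithiol | SCCCS | starting material
10 | 2-[6-chloro-3-geranyl-2,4-bis(methoxymethoxy)phenyl]-1,3-dithiane | CC(C)=CCC/C(C)=C/Cc1c(OCOC)cc(Cl)c(C2SCCCS2)c1OCOC | intermediate
11 | (R)-styrene oxide [(2R)-2-phenyloxirane] | C1O[C@@H]1c1ccccc1 | starting material
12 | {2-[6-chloro-3-geranyl-2,4-bis(methoxymethoxy)phenyl]-1,3-dithian-2-yl}lithium | CC(C)=CCC/C(C)=C/Cc1c(OCOC)cc(Cl)c(C2([Li])SCCCS2)c1OCOC | intermediate
13 | (S)-2-{2-[6-chloro-3-geranyl-2,4-bis(methoxymethoxy)phenyl]-1,3-dithian-2-yl}-1-phenylethanol | CC(C)=CCC/C(C)=C/Cc1c(OCOC)cc(Cl)c(C2(C[C@H](O)c3ccccc3)SCCCS2)c1OCOC | intermediate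
14 | (S)-6-geranyl-5,7-bis(methoxymethoxy)-2-phenylspiro[chromane-4,2'-[1,3]dithiane] | CC(C)=CCC/C(C)=C/Cc1c(OCOC)cc2c(c1OCOC)C1(C[C@@H](c3ccccc3)O2)SCCCS1 | intermediate
15 | (S)-6-geranyl-5,7-bis(methoxymethoxy)flavanone | CC(C)=CCC/C(C)=C/Cc1c(OCOC)cc2c(c1OCOC)C(=O)C[C@@H](c1ccccc1)O2 | intermediate
16 | (S)-6-geranyl-5,7-dihydroxyflavanone | CC(C)=CCC/C(C)=C/Cc1c(O)cc2c(c1O)C(=O)C[C@@H](c1ccccc1)O2 | target

## Step count and least certain steps

Total: 8 steps. Longest linear sequence: 8 steps, from 1 to 16; compounds 3, 9 and 11 enter as purchased fragments.

**Step 6 (key step).**
- **What may go wrong:** β-hydride elimination of the benzylic palladium alkoxide may outrun C–O reductive elimination, oxidising the carbinol and reducing the C–Cl bond. A thioketal sulfur may chelate the arylpalladium centre through a five-membered ring and slow alkoxide binding. Oxidative addition into the hindered chloride may be slow.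
- **Fallback:** a metal-free closure of the same O1–C8a bond, setting out from 13 and returning at 14. Excess lithium 2,2,6,6-tetramethylpiperidide in THF, −78 °C → rt, deprotonates the hydroxyl and the C8–H (the position flanked by chlorine and the C7 acetal ether, the same kind of site metalated in step 3). Loss of LiCl gives the C8–C8a aryne alkoxide F1. Its tethered alkoxide can only reach C8a, which is also the electronically preferred terminus distal to the C7 oxygen, and protonation at C8 on work-up gives 14. Intramolecular alkoxide addition to arynes is a known route to chromans, and C2 is again untouched.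

**Step 5.**
- **What may go wrong:** deprotonation may occur at the ring C8–H or at the benzylic–allylic CH2 of the chain instead of the hindered thioketal C–H, followed by loss of LiCl on warming. The crowded tertiary carbanion may attack the epoxide slowly, or partly at its benzylic carbon.
- **Fallback:** a route with no dithiane anion, setting out from 8 and returning at 13; it also bypasses step 4. Ohira–Bestmann homologation (dimethyl (1-diazo-2-oxopropyl)phosphonate, K2CO3, MeOH) gives the terminal alkyne F2. Acyl Sonogashira coupling with benzoyl chloride (PdCl2(PPh3)2, CuI, Et3N) gives the ynone F3. Base-mediated double conjugate addition of 9 (NaOMe, MeOH–CH2Cl2) places both sulfurs on the aryl-bearing carbon and gives the β-keto dithiane F4. Corey–Bakshi–Shibata reduction with (R)-1-methyl-3,3-diphenyltetrahydro-1H,3H-pyrrolo[1,2-c][1,3,2]oxazaborole and BH3·SMe2, with phenyl as the large group, should deliver the S carbinol 13. Here the configuration is set by the reagent instead of the chiral pool.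

**Step 4.**
- **What may go wrong:** Lewis acid and thiol together may strip the acetal ethers, the one ortho to the formyl group first, or acid may add to the chain olefins.
- **Fallback:** an acid-free entry to the dithiane, setting out from 7 (generated from 6 as in step 3) and returning at 10. The aryllithium is transmetalated with MgBr2·OEt2 at −78 °C to the arylmagnesium bromide F5, which does not eliminate halide on warming. F5 is then treated with 2-chloro-1,3-dithiane F6, a formyl cation equivalent prepared from 1,3-dithiane and N-chlorosuccinimide, to give 10 directly. The aldehyde is not made at all.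

**Step 2.**
- **What may go wrong:** metalation may occur next to chlorine rather than between the two acetal ethers, followed by loss of LiCl. Allylic transposition during the copper-mediated coupling may attach the chain through its tertiary carbon.
- **Fallback:** the metalation site is fixed by a halogen instead of by direction, setting out from 1 and returning at aryllithium 4. Iodination of 1 with I2 and NaHCO3 in water goes to the carbon between the two hydroxyls and gives 5-chloro-2-iodobenzene-1,3-diol F7. Protection as in step 1 gives 5-chloro-2-iodo-1,3-bis(methoxymethoxy)benzene F8. Iodine–lithium exchange (n-BuLi, THF, −78 °C) generates 4 unambiguously, and the copper-mediated geranylation proceeds as in step 2.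

## Further compounds

F1 | step 6 | C8–C8a aryne derived from 13 (drawn as the alcohol; present as its lithium alkoxide) | CC(C)=CCC/C(C)=C/CC1=C(OCOC)C#CC(C2(C[C@H](O)c3ccccc3)SCCCS2)=C1OCOC
F2 | step 5 | 1-chloro-2-ethynyl-4-geranyl-3,5-bis(methoxymethoxy)benzene | CC(C)=CCC/C(C)=C/Cc1c(OCOC)cc(Cl)c(C#C)c1OCOC
F3 | step 5 | 3-[6-chloro-3-geranyl-2,4-bis(methoxymethoxy)phenyl]-1-phenylprop-2-yn-1-one | CC(C)=CCC/C(C)=C/Cc1c(OCOC)cc(Cl)c(C#CC(=O)c2ccccc2)c1OCOC
F4 | step 5 | 2-{2-[6-chloro-3-geranyl-2,4-bis(methoxymethoxy)phenyl]-1,3-dithian-2-yl}-1-phenylethan-1-one | CC(C)=CCC/C(C)=C/Cc1c(OCOC)cc(Cl)c(C2(CC(=O)c3ccccc3)SCCCS2)c1OCOC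
F5 | step 4 | [6-chloro-3-geranyl-2,4-bis(methoxymethoxy)phenyl]magnesium bromide | CC(C)=CCC/C(C)=C/Cc1c(OCOC)cc(Cl)c([Mg]Br)c1OCOC
F6 | step 4 | 2-chloro-1,3-dithiane | ClC1SCCCS1
F7 | step 2 | 5-chloro-2-iodobenzene-1,3-diol | Oc1cc(Cl)cc(O)c1I
F8 | step 2 | 5-chloro-2-iodo-1,3-bis(methoxymethoxy)benzene | COCOc1cc(Cl)cc(OCOC)c1I
A1 | alternative 1 | 4-geranyl-3,5-bis(methoxymethoxy)-2-(trimethylsilyl)phenyl trifluoromethanesulfonate | CC(C)=CCC/C(C)=C/Cc1c(OCOC)cc(OS(=O)(=O)C(F)(F)F)c([Si](C)(C)C)c1OCOC
A2 | alternative 1 | (R)-3-[(4-methoxybenzyl)oxy]-3-phenylpropanoic acid | OC(=O)C[C@@H](OCc1ccc(OC)cc1)c1ccccc1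
A3 | alternative 1 | (R)-1-[3-geranyl-6-hydroxy-2,4-bis(methoxymethoxy)phenyl]-3-[(4-methoxybenzyl)oxy]-3-phenylpropan-1-one | CC(C)=CCC/C(C)=C/Cc1c(OCOC)cc(O)c(C(=O)C[C@@H](OCc2ccc(OC)cc2)c2ccccc2)c1OCOC
A4 | alternative 2 | 1-[6-(benzyloxy)-3-geranyl-2,4-bis(tert-butyldimethylsilyloxy)phenyl]-2-diazoethan-1-one | CC(C)=CCC/C(C)=C/Cc1c(O[Si](C)(C)C(C)(C)C)cc(OCc2ccccc2)c(C(=O)C=[N+]=[N-])c1O[Si](C)(C)C(C)(C)C
A5 | alternative 2 | (S)-5,7-bis(tert-butyldimethylsilyloxy)-6-geranylflavanone | CC(C)=CCC/C(C)=C/Cc1c(O[Si](C)(C)C(C)(C)C)cc2c(c1O[Si](C)(C)C(C)(C)C)C(=O)C[C@@H](c1ccccc1)O2
A6 | alternative 3 | 4-geranyl-2-iodo-3,5-bis(methoxymethoxy)phenol | CC(C)=CCC/C(C)=C/Cc1c(OCOC)cc(O)c(I)c1OCOC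
A7 | alternative 3 | phenylacetylene | C#Cc1ccccc1
A8 | alternative 3 | carbon monoxide | [C-]#[O+]
A9 | alternative 3 | 6-geranyl-5,7-bis(methoxymethoxy)flavone | CC(C)=CCC/C(C)=C/Cc1c(OCOC)cc2oc(-c3ccccc3)cc(=O)c2c1OCOC
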